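Ring A (the 2-heptyl-4,6-dimethoxybenzoyl ring) is built from a 2-pyrone instead of by substituting an arene. Ring A bonds C2–C3 and C4–C5 are disconnected: benzyl 6-heptyl-4-methoxy-2-pyrone-5-carboxylate already holds ring A atoms C1 (with the carboxyl carbon), C2 (heptyl), C6 (OMe) and C5, while 1,1-dimethoxyethene brings C3 and C4 with its methoxy group. One thermal operation performs the inverse-demand [4+2] addition, expels CO2 and methanol, and leaves the fully substituted benzoate. The feature exploited is the para relation between the C1 carboxyl and the C4 methoxy group of ring A, the natural outcome of this pyrone–ketene acetal pairing. Ring B is then attached through the depside ester.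

Key step: step 4

Remark: ring A is numbered from the carbon bearing the ester carbonyl (C1) and ring B from the carbon bearing CO2H; compounds 3 and 4 are drawn as single tautomers although both are largely enolised.

Step 1
Reactants: 1 dibenzyl 3-oxopentanedioate; 2 octanoyl chloride
Product: 3 dibenzyl 2-octanoyl-3-oxopentanedioate
Conditions: MgCl2 (1.1 equiv), pyridine (2.2 equiv), CH2Cl2, 0 °C; then 2 (1.0 equiv), 0 °C → rt; 1 M HCl work-up
Reagents that add atoms: none
Why: C-acylation of a β-keto ester by soft enolisation, in which the magnesium chelate of the 1,3-dicarbonyl unit is acylated at carbon by the acid chloride and the more acidic product, held as its own magnesium enolate, should resist a second acylation.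

Step 2
Reactants: 3 dibenzyl 2-octanoyl-3-oxopentanedioate
Product: 4 benzyl 6-heptyl-4-hydroxy-2-oxo-2H-pyran-5-carboxylate
Conditions: DBU (1.2 equiv), PhMe, rt → 60 °C; then 1 M HCl
Reagents that add atoms: none
Why: Base-induced lactonisation of a 3,5-dioxo ester to a 4-hydroxy-2-pyrone, in which the enolate oxygen of the octanoyl ketone attacks the remote benzyl ester (6-exo-trig acyl substitution, the only six-membered closure open to 3) and the pyrone rests as its stabilised anion until acidification.

Step 3
Reactants: 4 benzyl 6-heptyl-4-hydroxy-2-oxo-2H-pyran-5-carboxylate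
Product: 5 benzyl 6-heptyl-4-methoxy-2-oxo-2H-pyran-5-carboxylate
Conditions: Me2SO4 (1.2 equiv), K2CO3 (1.5 equiv), acetone, reflux
Reagents that add atoms: dimethyl sulfate, COS(=O)(=O)OC
Why: Williamson-type O-methylation of the ambident 4-hydroxy-2-pyrone anion with a hard electrophile, conditions that favour the 4-methoxy-2-pyrone over the 2-methoxy-4-pyrone and leave the lactone and benzyl ester untouched.

Step 4
Reactants: 5 benzyl 6-heptyl-4-methoxy-2-oxo-2H-pyran-5-carboxylate; 6 1,1-dimethoxyethene
Product: 9 benzyl 2-heptyl-4,6-dimethoxybenzoate, via bridged lactone cycloadduct 7 (not isolated), via cyclohexadiene ketal 8 (not isolated)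
Conditions: 6 (8 equiv), PhMe, base-washed sealed tube, 150 °C
Reagents that add atoms: none
Why: The electron-rich CH2 carbon of ketene acetal 6 attacks pyrone C6, which is the β-carbon of the C5 acrylate unit and the δ-carbon of the lactone carbonyl, while the acetal carbon bonds to pyrone C3, in an inverse-electron-demand Diels–Alder reaction that may be concerted and asynchronous or pass through a zwitterion. The closest known reaction is the cycloaddition of 2-pyrone-5-carboxylates with ketene acetals to give 4-alkoxybenzoates; here the 4-methoxy and 6-alkyl groups make the diene less electrophilic, which is answered by excess dienophile and 150 °C in a closed vessel. The new carbocycle (ring A) closes in an intermolecular [4+2] event, and if the second bond forms after the first it is a 6-exo-trig attack of the lactone enolate carbon C3 on the dimethoxycarbenium carbon. Bridged lactone 7 then loses CO2 by retro-[4+2], and diene 8, with its ketal carbon next to a CH2 group, aromatises by 1,2-elimination of methanol. No stereocentre remains, since the two bridgehead centres of 7 are erased on aromatisation. The one selectivity needed is the orientation of addition, secured by the C5 ester, which polarises the diene so that C6 and not C3 receives the nucleophilic terminus; the reverse orientation would put the new methoxy group beside the heptyl chain.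

Step 5
Reactants: 9 benzyl 2-heptyl-4,6-dimethoxybenzoate
Product: 10 2-heptyl-4,6-dimethoxybenzoic acid
Conditions: H2 (1 atm), 10 % Pd/C, EtOAc, rt
Reagents that add atoms: none
Why: Catalytic hydrogenolysis of the benzyl ester, a neutral deprotection that should leave the aryl methyl ethers, the arene and the alkyl chain unchanged.

Step 6
Reactants: 11 2-methoxy-6-methylbenzoic acid
Product: 12 tert-butyl 2-methoxy-6-methylbenzoate
Conditions: tert-butyl 2,2,2-trichloroacetimidate (2 equiv), BF3·OEt2 (5 mol %), CH2Cl2/cyclohexane, rt
Reagents that add atoms: tert-butyl 2,2,2-trichloroacetimidate, CC(C)(C)OC(=N)C(Cl)(Cl)Cl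
Why: Acid-catalysed tert-butylation with a trichloroacetimidate, in which the carboxyl oxygen captures the tert-butyl cation equivalent, so the 2,6-disubstitution that hinders acyl substitution is no obstacle.

Step 7
Reactants: 12 tert-butyl 2-methoxy-6-methylbenzoate; 13 1-iodobutane
Product: 14 tert-butyl 2-methoxy-6-pentylbenzoate
Conditions: LiN(iPr)2 (1.1 equiv), THF, −78 °C; then 13 (1.3 equiv), −78 °C → rt
Reagents that add atoms: none
Why: Lateral lithiation of an ortho-toluate followed by SN2 alkylation, in which the benzylic anion is stabilised as the ester dienolate and the tert-butyl ester flanked by two ortho groups should suppress self-condensation.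

Step 8
Reactants: 14 tert-butyl 2-methoxy-6-pentylbenzoate
Product: 16 tert-butyl 4-hydroxy-2-methoxy-6-pentylbenzoate, via aryl pinacol boronate 15 (not isolated)
Conditions: B2pin2 (1.0 equiv), [Ir(OMe)(cod)]2 (1.5 mol %), 4,4'-di-tert-butyl-2,2'-bipyridine (3 mol %), THF, 80 °C; evaporate; then acetone, aq. KHSO5 (as 2KHSO5·KHSO4·K2SO4), rt
Reagents that add atoms: bis(pinacolato)diboron, CC1(C)OB(OC1(C)C)B1OC(C)(C)C(C)(C)O1 (its boron stays only in 15); potassium peroxymonosulfate, [K+].[O-]S(=O)(=O)OO (gives the phenol oxygen of 16)
Why: Iridium-catalysed aromatic C–H borylation is sterically governed and should go to C4, the only ring C–H without an ortho substituent, and the boronate is then oxidised in the same flask by peroxymonosulfate through 1,2-migration of the aryl group from boron to oxygen.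

Step 9
Reactants: 10 2-heptyl-4,6-dimethoxybenzoic acid; 16 tert-butyl 4-hydroxy-2-methoxy-6-pentylbenzoate
Product: 18 tert-butyl 4-[(2-heptyl-4,6-dimethoxybenzoyl)oxy]-2-methoxy-6-pentylbenzoate, via acid chloride 17 (not isolated)
Conditions: 10, (COCl)2 (1.5 equiv), DMF (cat.), CH2Cl2, 0 °C → rt; evaporate; then 16 (1.0 equiv), NaH (1.1 equiv), THF, 0 °C → rt
Reagents that add atoms: oxalyl chloride, O=C(Cl)C(=O)Cl (its chlorine stays only in 17)
Why: Acid chloride formation through the Vilsmeier-type chloroiminium reagent followed by O-acylation of the sodium phenoxide (Schotten–Baumann-type esterification), where the unhindered C4 phenoxide of ring B and the acylium-like character of the electron-rich acid chloride offset the two ortho substituents.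

Step 10
Reactants: 18 tert-butyl 4-[(2-heptyl-4,6-dimethoxybenzoyl)oxy]-2-methoxy-6-pentylbenzoate
Product: 19 4-[(2-heptyl-4,6-dimethoxybenzoyl)oxy]-2-methoxy-6-pentylbenzoic acid
Conditions: CF3CO2H/CH2Cl2 (1:4), 0 °C → rt
Reagents that add atoms: none
Why: Acidolysis of the tert-butyl ester by alkyl–oxygen cleavage with loss of isobutene, which the aryl ester and methyl ethers should survive, and since every free ring position is flanked by two substituents, Friedel–Crafts tert-butylation is not expected.

Compound list
1 | dibenzyl 3-oxopentanedioate | O=C(CC(=O)OCc1ccccc1)CC(=O)OCc1ccccc1 | starting material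
2 | octanoyl chloride | CCCCCCCC(=O)Cl | starting material
3 | dibenzyl 2-octanoyl-3-oxopentanedioate (racemic, largely enolised) | CCCCCCCC(=O)C(C(=O)OCc1ccccc1)C(=O)CC(=O)OCc1ccccc1 | intermediate
4 | benzyl 6-heptyl-4-hydroxy-2-oxo-2H-pyran-5-carboxylate | CCCCCCCC1=C(C(=O)OCc2ccccc2)C(O)=CC(=O)O1 | intermediate
5 | benzyl 6-heptyl-4-methoxy-2-oxo-2H-pyran-5-carboxylate | CCCCCCCC1=C(C(=O)OCc2ccccc2)C(OC)=CC(=O)O1 | intermediate
6 | 1,1-dimethoxyethene | C=C(OC)OC | starting material
7 | benzyl 1-heptyl-5,8,8-trimethoxy-3-oxo-2-oxabicyclo[2.2.2]oct-5-ene-6-carboxylate (racemic; the two bridgeheads are fixed relative to each other by the bicycle) | CCCCCCCC12OC(=O)C(C(OC)=C1C(=O)OCc3ccccc3)C(OC)(OC)C2 | intermediate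
8 | benzyl 2-heptyl-4,4,6-trimethoxycyclohexa-1,5-diene-1-carboxylate | CCCCCCCC1=C(C(=O)OCc2ccccc2)C(OC)=CC(OC)(OC)C1 | intermediate
9 | benzyl 2-heptyl-4,6-dimethoxybenzoate | CCCCCCCc1cc(OC)cc(OC)c1C(=O)OCc1ccccc1 | intermediate
10 | 2-heptyl-4,6-dimethoxybenzoic acid | CCCCCCCc1cc(OC)cc(OC)c1C(=O)O | intermediate
11 | 2-methoxy-6-methylbenzoic acid | COc1cccc(C)c1C(=O)O | starting material
12 | tert-butyl 2-methoxy-6-methylbenzoate | COc1cccc(C)c1C(=O)OC(C)(C)C | intermediate
13 | 1-iodobutane | CCCCI | starting material
14 | tert-butyl 2-methoxy-6-pentylbenzoate | CCCCCc1cccc(OC)c1C(=O)OC(C)(C)C | intermediate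
15 | tert-butyl 2-methoxy-6-pentyl-4-(4,4,5,5-tetramethyl-1,3,2-dioxaborolan-2-yl)benzoate | CCCCCc1cc(B2OC(C)(C)C(C)(C)O2)cc(OC)c1C(=O)OC(C)(C)C | intermediate
16 | tert-butyl 4-hydroxy-2-methoxy-6-pentylbenzoate | CCCCCc1cc(O)cc(OC)c1C(=O)OC(C)(C)C | intermediate
17 | 2-heptyl-4,6-dimethoxybenzoyl chloride | CCCCCCCc1cc(OC)cc(OC)c1C(=O)Cl | intermediate
18 | tert-butyl 4-[(2-heptyl-4,6-dimethoxybenzoyl)oxy]-2-methoxy-6-pentylbenzoate | CCCCCCCc1cc(OC)cc(OC)c1C(=O)Oc1cc(CCCCC)c(C(=O)OC(C)(C)C)c(OC)c1 | intermediate
19 | 4-[(2-heptyl-4,6-dimethoxybenzoyl)oxy]-2-methoxy-6-pentylbenzoic acid | CCCCCCCc1cc(OC)cc(OC)c1C(=O)Oc1cc(CCCCC)c(C(=O)O)c(OC)c1 | target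

Total step count: 10. Longest linear sequence: 7 steps (steps 1, 2, 3, 4, 5, 9, 10, from dibenzyl 3-oxopentanedioate); the ring B branch (steps 6, 7, 8) joins at step 9.

Steps most likely to fail

Step 4. The deactivated diene may react too slowly, so that oligomerisation of the ketene acetal, or its addition to pyrone C4 with loss of methoxide, outruns ring formation. The fallback makes ring A by substitution of a preformed arene, using reaction types already in the route; it sets out from tert-butyl 2-methoxy-6-methylbenzoate 12 and returns at acid 10. Lateral lithiation of 12 with LiN(iPr)2 and alkylation with 1-iodohexane should give tert-butyl 2-heptyl-6-methoxybenzoate F1. Iridium-catalysed C–H borylation at the unflanked C4 position should give tert-butyl 2-heptyl-6-methoxy-4-(4,4,5,5-tetramethyl-1,3,2-dioxaborolan-2-yl)benzoate F2, oxidised in the same flask with KHSO5 to tert-butyl 2-heptyl-4-hydroxy-6-methoxybenzoate F3. O-Methylation with Me2SO4/K2CO3 should give tert-butyl 2-heptyl-4,6-dimethoxybenzoate F4, and CF3CO2H should release 10, from which step 9 follows.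

Step 9. Acyl transfer may stall because the carbonyl carbon of 17 is shielded by the ortho heptyl and methoxy groups, so that hydrolysis of the acid chloride on work-up becomes the main event. The fallback makes the aryl C–O bond instead of the acyl C–O bond; it sets out from 14 and acid 10 and returns at 18. Boronate 15 would be isolated from the borylation of 14 and cleaved with NaIO4/NH4OAc in aqueous acetone to [4-(tert-butoxycarbonyl)-3-methoxy-5-pentylphenyl]boronic acid F5. F5 would then be coupled with 10 by copper-mediated oxidative O-arylation of the carboxylic acid (Chan–Lam-type; Cu(OSO2CF3)2, urea, EtOAc, air, 60 °C), in which the hindered acid reacts through its unhindered carboxylate oxygen.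

Step 1. Acylation may go to the enol oxygen or occur a second time at the other methylene group, and the product may lactonise or lose an ester group in an uncontrolled way during work-up. The fallback assembles the pyrone from a β-keto ester and a malonyl unit; it sets out from octanoyl chloride 2 and returns at hydroxypyrone 4, replacing steps 1 and 2. Acylation of Meldrum's acid with 2 (pyridine, CH2Cl2) should give 5-(1-hydroxyoctylidene)-2,2-dimethyl-1,3-dioxane-4,6-dione F6, which on heating with benzyl alcohol in toluene should give benzyl 3-oxodecanoate F7. Condensation of F7 with malonyl dichloride, by C-acylation at its α-carbon and O-acylation of the ketone enol, should give 4 directly.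

Further compounds
F1 | step 4 | tert-butyl 2-heptyl-6-methoxybenzoate | CCCCCCCc1cccc(OC)c1C(=O)OC(C)(C)C
F2 | step 4 | tert-butyl 2-heptyl-6-methoxy-4-(4,4,5,5-tetramethyl-1,3,2-dioxaborolan-2-yl)benzoate | CCCCCCCc1cc(B2OC(C)(C)C(C)(C)O2)cc(OC)c1C(=O)OC(C)(C)C
F3 | step 4 | tert-butyl 2-heptyl-4-hydroxy-6-methoxybenzoate | CCCCCCCc1cc(O)cc(OC)c1C(=O)OC(C)(C)C
F4 | step 4 | tert-butyl 2-heptyl-4,6-dimethoxybenzoate | CCCCCCCc1cc(OC)cc(OC)c1C(=O)OC(C)(C)C
F5 | step 9 | [4-(tert-butoxycarbonyl)-3-methoxy-5-pentylphenyl]boronic acid | CCCCCc1cc(B(O)O)cc(OC)c1C(=O)OC(C)(C)C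
F6 | step 1 | 5-(1-hydroxyoctylidene)-2,2-dimethyl-1,3-dioxane-4,6-dione | CCCCCCCC(O)=C1C(=O)OC(C)(C)OC1=O
F7 | step 1 | benzyl 3-oxodecanoate | CCCCCCCC(=O)CC(=O)OCc1ccccc1
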